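**Strategy**

The dihydropyran ring is cut at C3–C4 and at O1–C8a. In one flask a benzylic Grignard reagent (C4, on a hexasubstituted fluoroarene that already carries the C5 oxygen, C6 ester, C7 methyl and C8 prenyl groups) opens an enantiopure trityl 2-methylglycidyl ether at its CH2 carbon, and the tertiary alkoxide so formed displaces fluoride from C8a. The step exploits two features: C8a lies para to the C6 carboxyl group on the benzene ring, which activates it for substitution, and the O1–C2–C3 unit around the quaternary stereocentre C2 maps onto a 2,2-disubstituted oxirane from the chiral pool. The dienyl chain is grown afterwards from the C2 CH2OH group.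

Key step: step 8

Remark on the chemistry: chroman numbering (O1, C2, C3, C4, C4a, C5–C8, C8a) is used for the target and, by analogy, for the arene precursors. The target SMILES encodes the (2R) enantiomer. Oxirane 13 is (R) although it is made from (S)-12, because O-tritylation changes the CIP ranking and not the geometry.

**Route**

Step 1
Reactants: 1 3-fluoro-5-methylphenol
Product: 2 4-bromo-3-fluoro-5-methylphenol
Conditions: NBS (1.0 equiv), MeCN, –20 → 0 °C
Reagents that add atoms: N-bromosuccinimide, O=C1CCC(=O)N1Br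
Why: Electrophilic aromatic bromination; the hydroxyl group should direct bromine to its para position (between F and CH3), as it does in other 3,5-disubstituted phenols.

Step 2
Reactants: 2 4-bromo-3-fluoro-5-methylphenol
Product: 3 2-bromo-1-fluoro-5-(methoxymethoxy)-3-methylbenzene
Conditions: MOMCl, i-Pr2NEt, CH2Cl2, 0 °C → rt
Reagents that add atoms: chloromethyl methyl ether, COCCl
Why: Williamson-type O-alkylation of the phenol; the MOM ether protects the oxygen and is the directing group for both later ortho-lithiations.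

Step 3
Reactants: 3 2-bromo-1-fluoro-5-(methoxymethoxy)-3-methylbenzene; 4 1-bromo-3-methylbut-2-ene (prenyl bromide)
Product: 6 1-fluoro-5-(methoxymethoxy)-3-methyl-2-(3-methylbut-2-en-1-yl)benzene, via arylmagnesium chloride 5 (not isolated)
Conditions: i-PrMgCl·LiCl, THF, 0 °C → rt; then CuI (5 mol %), 4, –20 → 0 °C
Reagents that add atoms: none
Why: Bromine–magnesium exchange (accelerated by the ortho fluorine) followed by copper-catalysed allylic substitution at the unhindered CH2 terminus of prenyl bromide should install the C8 prenyl group.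

Step 4
Reactants: 6 1-fluoro-5-(methoxymethoxy)-3-methyl-2-(3-methylbut-2-en-1-yl)benzene
Product: 8 1-[2-fluoro-6-(methoxymethoxy)-4-methyl-3-(3-methylbut-2-en-1-yl)phenyl]-N,N-dimethylmethanamine, via aryllithium 7 (not isolated)
Conditions: n-BuLi, THF, –78 °C; then CH2=NMe2+ I–, –78 → –30 °C
Reagents that add atoms: N,N-dimethylmethyleneiminium iodide, C=[N+](C)C.[I-]
Why: Directed ortho-metalation at the C–H flanked by F and OMOM, the most acidic and doubly coordinated ring position, followed by Mannich-type trapping with the iminium salt should give the benzylic amine that carries the future C4.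

Step 5
Reactants: 8 1-[2-fluoro-6-(methoxymethoxy)-4-methyl-3-(3-methylbut-2-en-1-yl)phenyl]-N,N-dimethylmethanamine
Product: 10 2-(trimethylsilyl)ethyl 3-[(dimethylamino)methyl]-4-fluoro-2-(methoxymethoxy)-6-methyl-5-(3-methylbut-2-en-1-yl)benzoate, via aryllithium 9 (not isolated)
Conditions: s-BuLi, TMEDA, THF, –78 °C; then ClCO2CH2CH2SiMe3, –78 → –20 °C
Reagents that add atoms: 2-(trimethylsilyl)ethyl chloroformate, C[Si](C)(C)CCOC(=O)Cl
Why: Second directed ortho-metalation at the only ring C–H left, which lies ortho to OMOM, and acylation of the aryllithium by the chloroformate should give the hindered silylethyl ester; the CH2NMe2 group is inert to alkyllithium.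

Step 6
Reactants: 10 2-(trimethylsilyl)ethyl 3-[(dimethylamino)methyl]-4-fluoro-2-(methoxymethoxy)-6-methyl-5-(3-methylbut-2-en-1-yl)benzoate
Product: 11 2-(trimethylsilyl)ethyl 3-(chloromethyl)-4-fluoro-2-(methoxymethoxy)-6-methyl-5-(3-methylbut-2-en-1-yl)benzoate
Conditions: ClCO2Et, THF, 0 °C → rt
Reagents that add atoms: ethyl chloroformate, CCOC(=O)Cl
Why: Chloroformate-induced dealkylative chlorination of a benzylic tertiary amine (von Braun-type): N-acylation gives an acylammonium ion that chloride cleaves at the activated benzylic carbon.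

Step 7
Reactants: 12 [(2S)-2-methyloxiran-2-yl]methanol ((S)-2-methylglycidol)
Product: 13 (2R)-2-methyl-2-[(triphenylmethoxy)methyl]oxirane
Conditions: TrCl, Et3N, DMAP (cat.), CH2Cl2, 0 °C → rt
Reagents that add atoms: trityl chloride, ClC(c1ccccc1)(c1ccccc1)c1ccccc1
Why: Amine-mediated O-tritylation of the primary alcohol without alkoxide formation, so no Payne rearrangement can scramble the stereocentre, whose geometry is unchanged.

Step 8
Reactants: 11 2-(trimethylsilyl)ethyl 3-(chloromethyl)-4-fluoro-2-(methoxymethoxy)-6-methyl-5-(3-methylbut-2-en-1-yl)benzoate; 13 (2R)-2-methyl-2-[(triphenylmethoxy)methyl]oxirane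
Product: 16 2-(trimethylsilyl)ethyl (2R)-5-(methoxymethoxy)-2,7-dimethyl-8-(3-methylbut-2-en-1-yl)-2-[(triphenylmethoxy)methyl]-3,4-dihydro-2H-chromene-6-carboxylate, via benzylic Grignard reagent 14 (not isolated), via magnesium alkoxide 15 (not isolated)
Conditions: Mg turnings, LiCl, THF, 0 °C (slow addition of 11); then 13, CuI (10 mol %), –40 → 0 °C; then KOt-Bu (1.1 equiv), DMPU, 0 → 50 °C
Reagents that add atoms: none
Why: Magnesium inserts into the benzylic C–Cl bond of 11 and the benzylic Grignard reagent 14, under CuI catalysis, opens oxirane 13 by SN2 attack at its unsubstituted CH2 carbon (C3–C4) to give tertiary alkoxide 15, which after potassium exchange attacks C8a by addition–elimination through a Meisenheimer intermediate stabilised by the para C6 ester and expels fluoride (O1–C8a). The closest known reactions are the copper-catalysed opening of 2,2-disubstituted epoxides by benzylmagnesium halides and the intramolecular SNAr etherification of ortho-fluoroaryl alkoxides to chromans, run here as one domino sequence. The dihydropyran ring closes in a 6-exo-trig mode with the arene carbon C8a as the trigonal electrophile. No new stereocentre is formed: the quaternary C2 comes from (S)-2-methylglycidol and none of its four bonds is broken, so its configuration should be carried into 16 unchanged. The step needs regioselective epoxide opening, secured by the steric difference between the CH2 and the fully substituted oxirane carbon, and chemoselectivity of the Grignard reagent for the epoxide over the ester, secured by the two ortho substituents (OMOM and CH3) that shield the ester carbonyl. O-arylation can occur only at C8a, which bears the sole leaving group and gives a six-membered ring, and the released fluoride should be held as an insoluble potassium or magnesium salt so that the silylethyl ester is not cleaved.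

Step 9
Reactants: 16 2-(trimethylsilyl)ethyl (2R)-5-(methoxymethoxy)-2,7-dimethyl-8-(3-methylbut-2-en-1-yl)-2-[(triphenylmethoxy)methyl]-3,4-dihydro-2H-chromene-6-carboxylate
Product: 17 2-(trimethylsilyl)ethyl (2R)-5-hydroxy-2-(hydroxymethyl)-2,7-dimethyl-8-(3-methylbut-2-en-1-yl)-3,4-dihydro-2H-chromene-6-carboxylate
Conditions: HCl (cat.), MeOH/THF, rt
Reagents that add atoms: none
Why: Acid-catalysed methanolysis cleaves the trityl ether (SN1) and the aryl MOM acetal in one operation, at a stage where the C2 ether is not yet allylic; the hindered silylethyl ester and the prenyl group should survive dilute HCl at room temperature.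

Step 10
Reactants: 17 2-(trimethylsilyl)ethyl (2R)-5-hydroxy-2-(hydroxymethyl)-2,7-dimethyl-8-(3-methylbut-2-en-1-yl)-3,4-dihydro-2H-chromene-6-carboxylate
Product: 18 2-(trimethylsilyl)ethyl (2R)-2-formyl-5-hydroxy-2,7-dimethyl-8-(3-methylbut-2-en-1-yl)-3,4-dihydro-2H-chromene-6-carboxylate
Conditions: SO3·pyridine, DMSO, i-Pr2NEt, CH2Cl2, 0 °C
Reagents that add atoms: none
Why: Parikh–Doering oxidation of the neopentyl-type primary alcohol should give the aldehyde without touching the hydrogen-bonded phenol, and C2 cannot epimerise because it bears no hydrogen.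

Step 11
Reactants: 4 1-bromo-3-methylbut-2-ene (prenyl bromide); 19 triethyl phosphite
Product: 20 diethyl (3-methylbut-2-en-1-yl)phosphonate
Conditions: neat, 120 °C, bromoethane distilled off
Reagents that add atoms: none
Why: Michaelis–Arbuzov reaction of the primary allylic bromide with the phosphite, driven by loss of volatile bromoethane.

Step 12
Reactants: 18 2-(trimethylsilyl)ethyl (2R)-2-formyl-5-hydroxy-2,7-dimethyl-8-(3-methylbut-2-en-1-yl)-3,4-dihydro-2H-chromene-6-carboxylate; 20 diethyl (3-methylbut-2-en-1-yl)phosphonate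
Product: 22 2-(trimethylsilyl)ethyl (2R)-5-hydroxy-2,7-dimethyl-8-(3-methylbut-2-en-1-yl)-2-[(1E)-4-methylpenta-1,3-dien-1-yl]-3,4-dihydro-2H-chromene-6-carboxylate, via lithiated phosphonate 21 (not isolated)
Conditions: 20 (3.3 equiv), n-BuLi (3.2 equiv), THF, –78 °C; then 18, DMPU, –78 °C → rt
Reagents that add atoms: none
Why: Horner–Wadsworth–Emmons olefination with an allylic phosphonate anion, whose first equivalent deprotonates the phenol: attack through the α-carbon is expected because the γ-carbon is fully substituted, and elimination should give the (E)-C1'=C2' alkene.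

Step 13
Reactants: 22 2-(trimethylsilyl)ethyl (2R)-5-hydroxy-2,7-dimethyl-8-(3-methylbut-2-en-1-yl)-2-[(1E)-4-methylpenta-1,3-dien-1-yl]-3,4-dihydro-2H-chromene-6-carboxylate
Product: 23 (2R)-5-hydroxy-2,7-dimethyl-8-(3-methylbut-2-en-1-yl)-2-[(1E)-4-methylpenta-1,3-dien-1-yl]-3,4-dihydro-2H-chromene-6-carboxylic acid
Conditions: TBAF, THF, 0 °C → rt; then cold dilute HCl to pH 4
Reagents that add atoms: none
Why: Fluoride attacks silicon and the β-silylethyl ester fragments to ethene and the carboxylate (fluoride-induced 1,2-elimination), which avoids acid, to which the dienyl tertiary aryl ether is labile, and heat, which would decarboxylate the salicylic acid.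

**Compound list**

1 | 3-fluoro-5-methylphenol | Cc1cc(O)cc(F)c1 | starting material
2 | 4-bromo-3-fluoro-5-methylphenol | Cc1cc(O)cc(F)c1Br | intermediate
3 | 2-bromo-1-fluoro-5-(methoxymethoxy)-3-methylbenzene | Cc1cc(OCOC)cc(F)c1Br | intermediate
4 | 1-bromo-3-methylbut-2-ene (prenyl bromide) | CC(C)=CCBr | starting material
5 | [2-fluoro-4-(methoxymethoxy)-6-methylphenyl]magnesium chloride | Cc1cc(OCOC)cc(F)c1[Mg]Cl | intermediate
6 | 1-fluoro-5-(methoxymethoxy)-3-methyl-2-(3-methylbut-2-en-1-yl)benzene | Cc1cc(OCOC)cc(F)c1CC=C(C)C | intermediate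
7 | [2-fluoro-6-(methoxymethoxy)-4-methyl-3-(3-methylbut-2-en-1-yl)phenyl]lithium | Cc1cc(OCOC)c([Li])c(F)c1CC=C(C)C | intermediate
8 | 1-[2-fluoro-6-(methoxymethoxy)-4-methyl-3-(3-methylbut-2-en-1-yl)phenyl]-N,N-dimethylmethanamine | Cc1cc(OCOC)c(CN(C)C)c(F)c1CC=C(C)C | intermediate
9 | {3-[(dimethylamino)methyl]-4-fluoro-2-(methoxymethoxy)-6-methyl-5-(3-methylbut-2-en-1-yl)phenyl}lithium | Cc1c([Li])c(OCOC)c(CN(C)C)c(F)c1CC=C(C)C | intermediate
10 | 2-(trimethylsilyl)ethyl 3-[(dimethylamino)methyl]-4-fluoro-2-(methoxymethoxy)-6-methyl-5-(3-methylbut-2-en-1-yl)benzoate | Cc1c(C(=O)OCC[Si](C)(C)C)c(OCOC)c(CN(C)C)c(F)c1CC=C(C)C | intermediate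
11 | 2-(trimethylsilyl)ethyl 3-(chloromethyl)-4-fluoro-2-(methoxymethoxy)-6-methyl-5-(3-methylbut-2-en-1-yl)benzoate | Cc1c(C(=O)OCC[Si](C)(C)C)c(OCOC)c(CCl)c(F)c1CC=C(C)C | intermediate
12 | [(2S)-2-methyloxiran-2-yl]methanol ((S)-2-methylglycidol) | OC[C@@]1(C)CO1 | starting material
13 | (2R)-2-methyl-2-[(triphenylmethoxy)methyl]oxirane | C(c2ccccc2)(c2ccccc2)(c2ccccc2)OC[C@@]1(C)CO1 | intermediate
14 | chloro{[6-fluoro-2-(methoxymethoxy)-4-methyl-5-(3-methylbut-2-en-1-yl)-3-{[2-(trimethylsilyl)ethoxy]carbonyl}phenyl]methyl}magnesium (benzylic Grignard reagent from 11) | Cc1c(C(=O)OCC[Si](C)(C)C)c(OCOC)c(C[Mg]Cl)c(F)c1CC=C(C)C | intermediate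
15 | chloromagnesium alkoxide of 2-(trimethylsilyl)ethyl 4-fluoro-3-[(3R)-3-hydroxy-3-methyl-4-(triphenylmethoxy)butyl]-2-(methoxymethoxy)-6-methyl-5-(3-methylbut-2-en-1-yl)benzoate | C(c2ccccc2)(c2ccccc2)(c2ccccc2)OC[C@@](O[Mg]Cl)(C)CCc1c(OCOC)c(C(=O)OCC[Si](C)(C)C)c(C)c(CC=C(C)C)c1F | intermediate
16 | 2-(trimethylsilyl)ethyl (2R)-5-(methoxymethoxy)-2,7-dimethyl-8-(3-methylbut-2-en-1-yl)-2-[(triphenylmethoxy)methyl]-3,4-dihydro-2H-chromene-6-carboxylate | C(c3ccccc3)(c3ccccc3)(c3ccccc3)OC[C@@]1(C)CCc2c(OCOC)c(C(=O)OCC[Si](C)(C)C)c(C)c(CC=C(C)C)c2O1 | intermediate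
17 | 2-(trimethylsilyl)ethyl (2R)-5-hydroxy-2-(hydroxymethyl)-2,7-dimethyl-8-(3-methylbut-2-en-1-yl)-3,4-dihydro-2H-chromene-6-carboxylate | OC[C@@]1(C)CCc2c(O)c(C(=O)OCC[Si](C)(C)C)c(C)c(CC=C(C)C)c2O1 | intermediate
18 | 2-(trimethylsilyl)ethyl (2R)-2-formyl-5-hydroxy-2,7-dimethyl-8-(3-methylbut-2-en-1-yl)-3,4-dihydro-2H-chromene-6-carboxylate | O=C[C@@]1(C)CCc2c(O)c(C(=O)OCC[Si](C)(C)C)c(C)c(CC=C(C)C)c2O1 | intermediate
19 | triethyl phosphite | CCOP(OCC)OCC | starting material
20 | diethyl (3-methylbut-2-en-1-yl)phosphonate | CCOP(=O)(CC=C(C)C)OCC | intermediate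
21 | diethyl (1-lithio-3-methylbut-2-en-1-yl)phosphonate | CCOP(=O)(OCC)C([Li])C=C(C)C | intermediate
22 | 2-(trimethylsilyl)ethyl (2R)-5-hydroxy-2,7-dimethyl-8-(3-methylbut-2-en-1-yl)-2-[(1E)-4-methylpenta-1,3-dien-1-yl]-3,4-dihydro-2H-chromene-6-carboxylate | CC(C)=C/C=C/[C@@]1(C)CCc2c(O)c(C(=O)OCC[Si](C)(C)C)c(C)c(CC=C(C)C)c2O1 | intermediate
23 | (2R)-5-hydroxy-2,7-dimethyl-8-(3-methylbut-2-en-1-yl)-2-[(1E)-4-methylpenta-1,3-dien-1-yl]-3,4-dihydro-2H-chromene-6-carboxylic acid | CC(C)=C/C=C/[C@@]1(C)CCc2c(O)c(C(=O)O)c(C)c(CC=C(C)C)c2O1 | target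

**Step count**

Total steps: 13. Longest linear sequence: 11 steps (steps 1–6, 8–10, 12 and 13, from compound 1).

**Steps most likely to fail**

1. Step 8. Magnesium insertion may be accompanied by Wurtz homocoupling, the benzylic Grignard reagent may be quenched by proton transfer from the C7 methyl group (ortho to the ester), and fluoride displacement may be slow because the doubly ortho-substituted ester is twisted out of conjugation. Fallback: from benzylic chloride 11, displacement with PhSO2Na (DMF, rt) should give the benzylic phenyl sulfone F1. Its α-sulfonyl carbanion (LiN(SiMe3)2, THF/DMPU, –78 °C) is far more acidic than the C7 methyl group and compatible with the ester. It should open oxirane 13 at CH2, and on warming to 60 °C the alkoxide should close onto C8a to give the 4-(phenylsulfonyl)chroman F2 as a mixture of C4 epimers. Reductive desulfonylation (Na/Hg, Na2HPO4, MeOH/THF, –20 °C) returns to 16.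

2. Step 5. Deprotonation at the allylic and benzylic CH2 of the prenyl group may compete with lithiation of the hindered ring C–H between OMOM and CH3. Fallback: the carboxyl carbon is introduced by phenoxide-directed electrophilic substitution in place of an aryl anion. From amine 8, HCl in MeOH should remove the MOM group to give the phenol F3. Magnesium-phenoxide-directed ortho-formylation (MgCl2, Et3N, paraformaldehyde, MeCN, reflux) at the only free ring position should give the salicylaldehyde F4. Re-protection (NaH, MOMCl, THF) gives the MOM ether aldehyde F5, and Pinnick oxidation (NaClO2, NaH2PO4, 2-methylbut-2-ene, t-BuOH/H2O) gives the benzoic acid F6. Mitsunobu esterification with 2-(trimethylsilyl)ethanol (PPh3, DIAD, THF) returns to 10.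

3. Step 12. The allylic phosphonate anion may attack partly through its γ-carbon, addition to the α-quaternary aldehyde may be slow, and E/Z control in the elimination may be incomplete. Fallback: from aldehyde 18, Takai olefination (CrCl2, CHI3, THF, 0 °C) should give the (E)-vinyl iodide F7 with the E-selectivity typical of α-branched aldehydes. Suzuki–Miyaura coupling with 2-methylprop-1-enylboronic acid pinacol ester (Pd(PPh3)4, K2CO3, THF/H2O, 50 °C) then returns to 22 with the double-bond geometry retained.

**Further compounds**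

F1 | step 8 | 2-(trimethylsilyl)ethyl 4-fluoro-2-(methoxymethoxy)-6-methyl-5-(3-methylbut-2-en-1-yl)-3-[(phenylsulfonyl)methyl]benzoate | Cc1c(C(=O)OCC[Si](C)(C)C)c(OCOC)c(CS(=O)(=O)c2ccccc2)c(F)c1CC=C(C)C
F2 | step 8 | 2-(trimethylsilyl)ethyl (2R)-5-(methoxymethoxy)-2,7-dimethyl-8-(3-methylbut-2-en-1-yl)-4-(phenylsulfonyl)-2-[(triphenylmethoxy)methyl]-3,4-dihydro-2H-chromene-6-carboxylate (both C4 epimers) | C(c3ccccc3)(c3ccccc3)(c3ccccc3)OC[C@@]1(C)CC(S(=O)(=O)c3ccccc3)c2c(OCOC)c(C(=O)OCC[Si](C)(C)C)c(C)c(CC=C(C)C)c2O1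
F3 | step 5 | 2-[(dimethylamino)methyl]-3-fluoro-5-methyl-4-(3-methylbut-2-en-1-yl)phenol | Cc1cc(O)c(CN(C)C)c(F)c1CC=C(C)C
F4 | step 5 | 3-[(dimethylamino)methyl]-4-fluoro-2-hydroxy-6-methyl-5-(3-methylbut-2-en-1-yl)benzaldehyde | Cc1c(C=O)c(O)c(CN(C)C)c(F)c1CC=C(C)C
F5 | step 5 | 3-[(dimethylamino)methyl]-4-fluoro-2-(methoxymethoxy)-6-methyl-5-(3-methylbut-2-en-1-yl)benzaldehyde | Cc1c(C=O)c(OCOC)c(CN(C)C)c(F)c1CC=C(C)C
F6 | step 5 | 3-[(dimethylamino)methyl]-4-fluoro-2-(methoxymethoxy)-6-methyl-5-(3-methylbut-2-en-1-yl)benzoic acid | Cc1c(C(=O)O)c(OCOC)c(CN(C)C)c(F)c1CC=C(C)C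
F7 | step 12 | 2-(trimethylsilyl)ethyl (2R)-5-hydroxy-2-[(E)-2-iodoethenyl]-2,7-dimethyl-8-(3-methylbut-2-en-1-yl)-3,4-dihydro-2H-chromene-6-carboxylate | I/C=C/[C@@]1(C)CCc2c(O)c(C(=O)OCC[Si](C)(C)C)c(C)c(CC=C(C)C)c2O1
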